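The benzene ring of the indane is built last, around the C5 2-chloroethyl arm: with chlorine moved back from the side chain to ring carbon C6, C5 and its arm become a spirocyclopropane and the arene becomes a spiro[2.5]octa-4,6-diene. That diene arises from a cyclopentane-fused 3-carbomethoxy-2-pyranone and methyl 2-chloro-2-cyclopropylideneacetate by [4+2] cycloaddition and loss of CO2. In one operation the key step closes the six-membered carbocycle, places the C4 and C6 ester carbons, the C7 hydrogen and the fused cyclopentane, and aromatises without oxidant by chloride-mediated opening of the cyclopropane. Reduction and two site-differentiated acylations finish the target.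

Key step: step 6

Remark: arene positions use indane numbering (C4 acetoxymethyl, C5 2-chloroethyl, C6 butanoyloxymethyl, C7 H); the target has no stereocentre; compounds 1, 2, 4, 8 and 9 are taken as purchasable.

Step 1
Reactants: 1 3,3-dimethylcyclopentanone; 2 dimethyl malonate
Product: 3 dimethyl 2-(3,3-dimethylcyclopentylidene)malonate
Conditions: TiCl4 (2 equiv), pyridine (4 equiv), THF, 0 °C to rt
Reagents that add atoms: none
Why: Knoevenagel condensation under TiCl4/pyridine conditions is the established way to condense a ketone with a malonate, and the symmetric malonate leaves no alkene geometry to control.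

Step 2
Reactants: 3 dimethyl 2-(3,3-dimethylcyclopentylidene)malonate; 4 N,N-dimethylformamide dimethyl acetal
Product: 5 dimethyl 2-{(2E)-2-[(dimethylamino)methylidene]-4,4-dimethylcyclopentylidene}malonate
Conditions: neat 4 (3 equiv), 110 °C, MeOH distilled off
Reagents that add atoms: none
Why: Vinylogous aminomethylenation with an amide acetal runs through the dienolate of the alkylidene malonate, and because one of the two γ-methylenes is neopentyl (next to the quaternary carbon), condensation should occur at the other and give the less crowded E enamine.

Step 3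
Reactants: 5 dimethyl 2-{(2E)-2-[(dimethylamino)methylidene]-4,4-dimethylcyclopentylidene}malonate
Product: 7 methyl 6,6-dimethyl-3-oxo-3,5,6,7-tetrahydrocyclopenta[c]pyran-4-carboxylate, via hydroxymethylene diester 6 (not isolated)
Conditions: 2 M aq. HCl, AcOH, 70 °C
Reagents that add atoms: water, O
Why: Acid hydrolysis of the vinylogous enamine gives the hydroxymethylene compound, whose enol oxygen closes onto the neighbouring ester (enol lactonisation with loss of methanol), the classical 2-pyranone synthesis from 5-aminodienoates; the enol geometry equilibrates through the aldehyde tautomer.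

Step 4
Reactants: 8 tetrachlorocyclopropene; 9 ethylene
Product: 11 1-chloro-1-(trichloroethenyl)cyclopropane, via tetrachlorovinylcarbene 10 (not isolated)
Conditions: ethylene (ca. 20 bar), neat, autoclave, 170 °C
Reagents that add atoms: none
Why: Thermal ring opening of tetrachlorocyclopropene to the vinylcarbene and its [2+1] cycloaddition to ethylene is a documented pressure-vessel preparation of this vinylcyclopropane.

Step 5
Reactants: 11 1-chloro-1-(trichloroethenyl)cyclopropane
Product: 13 methyl 2-chloro-2-cyclopropylideneacetate, via ortho ester 12 (not isolated)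
Conditions: KOH, MeOH, reflux; then 10% aq. HCl, Et2O, rt
Reagents that add atoms: methanol, CO; water, O
Why: Methoxide displaces the cyclopropyl chloride in SN2' fashion and then replaces the two geminal allylic chlorides to give the ortho ester, which mild aqueous acid hydrolyses to the methyl ester (ortho ester hydrolysis), the established preparation of this dienophile.

Step 6
Reactants: 7 methyl 6,6-dimethyl-3-oxo-3,5,6,7-tetrahydrocyclopenta[c]pyran-4-carboxylate; 13 methyl 2-chloro-2-cyclopropylideneacetate
Product: 16 dimethyl 5-(2-chloroethyl)-2,2-dimethylindane-4,6-dicarboxylate, via bridged lactone 14 (not isolated), via spirodiene 15 (not isolated)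
Conditions: 7 (1.2 equiv), toluene, 2,6-di-tert-butyl-4-methylphenol (cat.), sealed tube, 130 °C; then Bu4NCl (10 mol %), 80 °C
Reagents that add atoms: none
Why: Proposed new method: the strained, captodative alkene 13 should add across C3 and C6 of pyranone 7 in an intermolecular [4+2] cycloaddition that closes the six-membered carbocycle as bridged lactone 14 (C6–H carbon to the C(Cl)CO2Me carbon, C3 to the cyclopropylidene carbon), and a retro-[4+2] then expels CO2 to leave cyclohexa-1,3-diene 15. Spirodiene 15 carries its chlorine on a doubly activated ring carbon (conjugated to the diene, bonded to the spiro carbon), so that chloride can depart while one cyclopropane C–C bond breaks and chloride attacks the cyclopropane CH2 (homo-SN2' through a phenonium-like transition state, with Bu4NCl turning over as chloride shuttle); the release of three-membered-ring strain together with the gain of aromaticity makes this strongly downhill and no oxidant is needed. The closest known reaction types are 2-pyranone Diels–Alder/CO2-extrusion benzannulation, Diels–Alder additions of 13 to dienes, and nucleophilic opening of spiro[2.5]octadienyl systems as in the illudin-to-illudalane aromatisation; their combination in one substrate is new. The bridgehead and C(Cl) stereocentres of 14 and the single C(Cl) centre of 15 arise without control (racemic, both chlorine orientations) and are all erased on aromatisation, so none has to be set. The step needs one regiochemical outcome, which is expected because this orientation puts the tied-back, sterically small spiro carbon next to the fully substituted ester-bearing C3 and the bulky chloro ester carbon at the unsubstituted C6–H terminus, and because it pairs the Michael-acceptor carbon of 13 with C3, the δ-carbon of the O1–C6=C5–C4=C3 dienol ether made more electron-rich by the two ring alkyl groups. The slight excess of 7, the radical inhibitor and the sealed vessel are meant to limit polymerisation of 13 and a second cycloaddition onto 15.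

Step 7
Reactants: 16 dimethyl 5-(2-chloroethyl)-2,2-dimethylindane-4,6-dicarboxylate
Product: 17 [5-(2-chloroethyl)-2,2-dimethylindane-4,6-diyl]dimethanol
Conditions: i-Bu2AlH (5 equiv), CH2Cl2, −78 to 0 °C; aq. potassium sodium tartrate, 0 °C
Reagents that add atoms: none
Why: Hydride reduction of both aryl methyl esters with i-Bu2AlH gives the benzylic alcohols without touching the primary alkyl chloride, and the weakly nucleophilic aluminium alkoxides plus a neutral tartrate work-up should prevent ring closure onto the chloroethyl arm to an isochroman.

Step 8
Reactants: 17 [5-(2-chloroethyl)-2,2-dimethylindane-4,6-diyl]dimethanol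
Product: 18 [5-(2-chloroethyl)-4-(hydroxymethyl)-2,2-dimethylindan-6-yl]methyl butanoate
Conditions: vinyl butanoate (3 equiv), immobilised Candida antarctica lipase B, t-BuOMe, 30 °C, stopped when 17 is consumed
Reagents that add atoms: vinyl butanoate, CCCC(=O)OC=C
Why: Lipase-catalysed irreversible transesterification with a vinyl ester responds strongly to crowding around a primary alcohol, so the C6 carbinol (one ortho substituent) should be acylated before the C4 carbinol wedged between the chloroethyl arm and the ring CH2.

Step 9
Reactants: 18 [5-(2-chloroethyl)-4-(hydroxymethyl)-2,2-dimethylindan-6-yl]methyl butanoate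
Product: 19 [4-(acetoxymethyl)-5-(2-chloroethyl)-2,2-dimethylindan-6-yl]methyl butanoate (CNP0321917.0)
Conditions: Ac2O, Et3N, DMAP (cat.), CH2Cl2, 0 °C to rt
Reagents that add atoms: acetic anhydride, CC(=O)OC(C)=O
Why: DMAP-catalysed acylation (nucleophilic acyl-transfer catalysis) esterifies the remaining hindered primary benzylic alcohol under conditions that leave the butanoate and the alkyl chloride untouched.

Compound list
1 | 3,3-dimethylcyclopentanone | CC1(C)CCC(=O)C1 | starting material
2 | dimethyl malonate | COC(=O)CC(=O)OC | starting material
3 | dimethyl 2-(3,3-dimethylcyclopentylidene)malonate | COC(=O)C(C(=O)OC)=C1CCC(C)(C)C1 | intermediate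
4 | N,N-dimethylformamide dimethyl acetal | COC(OC)N(C)C | starting material
5 | dimethyl 2-{(2E)-2-[(dimethylamino)methylidene]-4,4-dimethylcyclopentylidene}malonate | COC(=O)C(C(=O)OC)=C1CC(C)(C)C/C1=C\N(C)C | intermediate
6 | dimethyl 2-[2-(hydroxymethylidene)-4,4-dimethylcyclopentylidene]malonate (enol of the aldehyde, geometry mobile, not isolated) | COC(=O)C(C(=O)OC)=C1CC(C)(C)CC1=CO | intermediate
7 | methyl 6,6-dimethyl-3-oxo-3,5,6,7-tetrahydrocyclopenta[c]pyran-4-carboxylate (4,5-cyclopenta-fused 3-carbomethoxy-2-pyranone, C6–H in pyranone numbering) | COC(=O)C1=C2CC(C)(C)CC2=COC1=O | intermediate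
8 | tetrachlorocyclopropene | ClC1=C(Cl)C1(Cl)Cl | starting material
9 | ethylene | C=C | starting material
10 | tetrachlorovinylcarbene (1,2,3,3-tetrachloroprop-2-enylidene, not isolated) | ClC(Cl)=C(Cl)[C]Cl | intermediate
11 | 1-chloro-1-(trichloroethenyl)cyclopropane | ClC(Cl)=C(Cl)C1(Cl)CC1 | intermediate
12 | 1-(1-chloro-2,2,2-trimethoxyethylidene)cyclopropane (trimethyl ortho ester, not isolated) | COC(OC)(OC)C(Cl)=C1CC1 | intermediate
13 | methyl 2-chloro-2-cyclopropylideneacetate | COC(=O)C(Cl)=C1CC1 | intermediate
14 | bridged lactone: 2-oxabicyclo[2.2.2]oct-7-en-3-one with CO2Me on bridgehead C4, spirocyclopropane at C5, Cl and CO2Me on C6, 4,4-dimethylcyclopentene fused at C7–C8 (racemic, both chlorine orientations, not isolated) | O=C1OC2C(Cl)(C(=O)OC)C3(CC3)C1(C(=O)OC)C4=C2CC(C)(C)C4 | intermediate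
15 | dimethyl 6'-chloro-2',2'-dimethyl-1',2',3',6'-tetrahydrospiro[cyclopropane-1,5'-indene]-4',6'-dicarboxylate (racemic spiro[2.5]octadienyl chloride, not isolated) | COC(=O)C1(Cl)C=C2CC(C)(C)CC2=C(C(=O)OC)C13CC3 | intermediate
16 | dimethyl 5-(2-chloroethyl)-2,2-dimethylindane-4,6-dicarboxylate | COC(=O)c1cc2c(c(C(=O)OC)c1CCCl)CC(C)(C)C2 | intermediate
17 | [5-(2-chloroethyl)-2,2-dimethylindane-4,6-diyl]dimethanol | OCc1cc2c(c(CO)c1CCCl)CC(C)(C)C2 | intermediate
18 | [5-(2-chloroethyl)-4-(hydroxymethyl)-2,2-dimethylindan-6-yl]methyl butanoate | CCCC(=O)OCc1cc2c(c(CO)c1CCCl)CC(C)(C)C2 | intermediate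
19 | [4-(acetoxymethyl)-5-(2-chloroethyl)-2,2-dimethylindan-6-yl]methyl butanoate | CCCC(=O)OCc1cc2c(c(COC(C)=O)c1CCCl)CC(C)(C)C2 | target

Total step count: 9. Longest linear sequence: 7 steps (steps 1, 2, 3, 6, 7, 8, 9); the dienophile branch (steps 4, 5) joins at step 6.

Steps most likely to fail

Step 6. The cycloaddition may orient the other way round (acrylate-type dienophiles often place their acceptor-bearing carbon next to C3 of electron-poor 2-pyranones), which would lead to the 4,5-diester with the chloroethyl arm at C6. It may also be slow between two electron-poor partners, so that the dienophile polymerises, or the transfer of chloride from ring to side chain may stall. The fallback uses known chemistry, sets out from pyranone 7 and returns at diester 16. Tetrahydro-4H-pyran-4-one and pyrrolidine (toluene, water removed azeotropically) give the enamine 1-(3,6-dihydro-2H-pyran-4-yl)pyrrolidine F1. Its inverse-electron-demand Diels–Alder reaction with 7 (toluene, 80–110 °C) is a known aryl annulation of 3-carbomethoxy-2-pyranones, in which the nucleophilic enamine carbon bonds to C6–H and the aminated carbon to C3. After loss of CO2 and pyrrolidine it should give methyl 7,7-dimethyl-1,3,4,6,7,8-hexahydrocyclopenta[g]isochromene-5-carboxylate F2, the isochroman already holding the C5 two-carbon arm and the C6 carbon in the right places. Oxidation of the O-benzylic methylene (KMnO4, CuSO4·5H2O, CH2Cl2) gives methyl 7,7-dimethyl-1-oxo-1,3,4,6,7,8-hexahydrocyclopenta[g]isochromene-5-carboxylate F3. Chlorinative lactone opening (SOCl2, ZnCl2 cat., reflux) gives methyl 6-(chlorocarbonyl)-5-(2-chloroethyl)-2,2-dimethylindane-4-carboxylate F4, and quenching with methanol gives 16, from which step 7 continues.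

Step 8. Discrimination between the two primary benzylic hydroxyls may be insufficient, giving acylation at the C4 carbinol or double acylation. The fallback sets out from diol 17 and returns at target 19 through a protecting-group relay. A bulky silyl chloride (t-BuPh2SiCl, imidazole, CH2Cl2, 0 °C), far more sensitive to crowding than an acyl donor and giving easily separated monosilyl ethers, caps the C6 carbinol as {6-[(tert-butyldiphenylsilyloxy)methyl]-5-(2-chloroethyl)-2,2-dimethylindan-4-yl}methanol F5. Acetylation (Ac2O, Et3N, DMAP) gives {6-[(tert-butyldiphenylsilyloxy)methyl]-5-(2-chloroethyl)-2,2-dimethylindan-4-yl}methyl acetate F6. Non-basic desilylation (HF·pyridine, THF), which forms no alkoxide next to the chloroethyl arm, gives [5-(2-chloroethyl)-6-(hydroxymethyl)-2,2-dimethylindan-4-yl]methyl acetate F7. Butanoylation (butanoic anhydride, Et3N, DMAP) then gives 19.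

Step 2. The weakly acidic alkylidene malonate may condense slowly, partly at the neopentyl γ-methylene, or undergo retro-Knoevenagel cleavage at the temperature required. The fallback sets out from ketone 1 and returns at pyranone 7, putting the formyl carbon in before the malonate. Vilsmeier–Haack chloroformylation of 1 (POCl3, DMF; reaction on the unhindered α-methylene) gives 2-chloro-4,4-dimethylcyclopent-1-ene-1-carbaldehyde F8. Addition–elimination of sodium dimethyl malonate at the chlorine-bearing carbon (dimethyl malonate, NaH, THF) gives dimethyl 2-(2-formyl-4,4-dimethylcyclopent-1-en-1-yl)malonate F9, the aldehyde tautomer of 6. On acidification and warming (AcOH, aq. HCl) this lactonises with loss of methanol to 7.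

Further compounds
F1 | step 6 | 1-(3,6-dihydro-2H-pyran-4-yl)pyrrolidine | C1CCN(C1)C1=CCOCC1
F2 | step 6 | methyl 7,7-dimethyl-1,3,4,6,7,8-hexahydrocyclopenta[g]isochromene-5-carboxylate | COC(=O)c1c2CCOCc2cc2c1CC(C)(C)C2
F3 | step 6 | methyl 7,7-dimethyl-1-oxo-1,3,4,6,7,8-hexahydrocyclopenta[g]isochromene-5-carboxylate | COC(=O)c1c2CCOC(=O)c2cc2c1CC(C)(C)C2
F4 | step 6 | methyl 6-(chlorocarbonyl)-5-(2-chloroethyl)-2,2-dimethylindane-4-carboxylate | COC(=O)c1c(CCCl)c(C(Cl)=O)cc2c1CC(C)(C)C2
F5 | step 8 | {6-[(tert-butyldiphenylsilyloxy)methyl]-5-(2-chloroethyl)-2,2-dimethylindan-4-yl}methanol | OCc1c(CCCl)c(CO[Si](c2ccccc2)(c2ccccc2)C(C)(C)C)cc2c1CC(C)(C)C2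
F6 | step 8 | {6-[(tert-butyldiphenylsilyloxy)methyl]-5-(2-chloroethyl)-2,2-dimethylindan-4-yl}methyl acetate | CC(=O)OCc1c(CCCl)c(CO[Si](c2ccccc2)(c2ccccc2)C(C)(C)C)cc2c1CC(C)(C)C2
F7 | step 8 | [5-(2-chloroethyl)-6-(hydroxymethyl)-2,2-dimethylindan-4-yl]methyl acetate | CC(=O)OCc1c(CCCl)c(CO)cc2c1CC(C)(C)C2
F8 | step 2 | 2-chloro-4,4-dimethylcyclopent-1-ene-1-carbaldehyde | O=CC1=C(Cl)CC(C)(C)C1
F9 | step 2 | dimethyl 2-(2-formyl-4,4-dimethylcyclopent-1-en-1-yl)malonate | COC(=O)C(C(=O)OC)C1=C(C=O)CC(C)(C)C1
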